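Ring A (C1 carrying the CH2CH2 bridge, C2–H, C3–OMe, C4–benzyl, C5–OH, C6–benzyl) is disconnected at C4–C5 and C5–C6. The phenolic carbon C5, lying between the two benzylated carbons, is taken from carbon monoxide, and C4–C3–C2–C1–C6 from an acyclic 3-pivaloyloxy-1,4-enyne. One Rh(I)-catalysed [5+1] carbonylative benzannulation should form both bonds and the ring with all four carbon substituents in place, while the pivalate shifts to C3 and so leaves the two resorcinol oxygens differentiated. The precursor is the racemic E ester ArCH2–C≡C–CH(OPiv)–C(CH2CH2Ar')=CH–CH2Ar (Ar = 4-benzyloxyphenyl, Ar' = 3-methoxyphenyl), assembled by olefination, acetylide addition and in situ acylation.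

Key step: step 8

Assumption: the target has no stereocentre and no stereogenic double bond, so it is one achiral compound and no enantiocontrol is needed. The only stereochemical element carried is the E geometry of the trisubstituted alkene in compounds 8–15. The carbinol centre of 14 and 15 is left racemic on purpose, since it becomes the aromatic C2–H.

Step 1
Reactants: 1 triethyl phosphonoacetate; 2 1-(2-bromoethyl)-3-methoxybenzene
Product: 4 ethyl 2-(diethoxyphosphoryl)-4-(3-methoxyphenyl)butanoate (racemic), via sodium triethyl phosphonoacetate 3 (not isolated)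
Conditions: 1 (1.5 equiv), NaH, DMF, 0 °C; then 2, NaI (cat.), 60 °C
Reagents that add atoms: none
Why: SN2 C-alkylation of the soft, weakly basic phosphonate-stabilised carbanion with the primary bromide should outrun E2 to the styrene, the excess of 1 limiting dialkylation, and the new centre is racemic and is lost in step 3.

Step 2
Reactants: 5 2-[4-(benzyloxy)phenyl]ethanol
Product: 6 [4-(benzyloxy)phenyl]acetaldehyde
Conditions: Dess–Martin periodinane, CH2Cl2, 0 °C → rt; crude aldehyde used at once
Reagents that add atoms: none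
Why: Dess–Martin oxidation takes the primary alcohol to the aldehyde under near-neutral conditions that spare the benzyl ether and avoid enolisation of the sensitive arylacetaldehyde.

Step 3
Reactants: 4 ethyl 2-(diethoxyphosphoryl)-4-(3-methoxyphenyl)butanoate; 6 [4-(benzyloxy)phenyl]acetaldehyde
Product: 8 ethyl (2E)-4-[4-(benzyloxy)phenyl]-2-[2-(3-methoxyphenyl)ethyl]but-2-enoate, via sodiated phosphonate 7 (not isolated)
Conditions: 4 (1.2 equiv), NaH (1.1 equiv), THF, 0 °C; then 6, −78 °C → rt
Reagents that add atoms: none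
Why: The Horner–Wadsworth–Emmons olefination of an α-alkyl phosphonoacetate with an unhindered aldehyde is under thermodynamic control and should place the ester trans to the aldehyde-derived CH2Ar group (E), while base kept below the phosphonate in amount should prevent the skipped alkene from moving into conjugation with the arene.

Step 4
Reactants: 8 ethyl (2E)-4-[4-(benzyloxy)phenyl]-2-[2-(3-methoxyphenyl)ethyl]but-2-enoate
Product: 9 (2E)-4-[4-(benzyloxy)phenyl]-2-[2-(3-methoxyphenyl)ethyl]but-2-en-1-ol
Conditions: DIBAL-H (2.5 equiv), CH2Cl2, −78 °C → 0 °C; Rochelle salt work-up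
Reagents that add atoms: none
Why: DIBAL-H 1,2-reduction of an α,β-unsaturated ester gives the allylic alcohol without touching the alkene geometry or the ethers.

Step 5
Reactants: 9 (2E)-4-[4-(benzyloxy)phenyl]-2-[2-(3-methoxyphenyl)ethyl]but-2-en-1-ol
Product: 10 (2E)-4-[4-(benzyloxy)phenyl]-2-[2-(3-methoxyphenyl)ethyl]but-2-enal
Conditions: activated MnO2, CH2Cl2, rt
Reagents that add atoms: none
Why: MnO2 oxidation is selective for allylic alcohols and runs under neutral heterogeneous conditions, so the E geometry and the doubly activated CH2 group should be preserved.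

Step 6
Reactants: 11 4-(benzyloxy)benzyl bromide
Product: 12 1-(benzyloxy)-4-(prop-2-yn-1-yl)benzene
Conditions: ethynylmagnesium bromide (2 equiv), CuBr·SMe2 (10 mol %), THF, 0 °C → 50 °C
Reagents that add atoms: ethynylmagnesium bromide, C#C[Mg]Br
Why: Copper-catalysed sp3–sp cross-coupling of a benzylic bromide with an alkynyl Grignard reagent gives the 3-arylpropyne, the excess acetylide suppressing double benzylation.

Step 7
Reactants: 12 1-(benzyloxy)-4-(prop-2-yn-1-yl)benzene; 10 (2E)-4-[4-(benzyloxy)phenyl]-2-[2-(3-methoxyphenyl)ethyl]but-2-enal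
Product: 15 (5E)-1,7-bis[4-(benzyloxy)phenyl]-5-[2-(3-methoxyphenyl)ethyl]hept-5-en-2-yn-4-yl 2,2-dimethylpropanoate (racemic), via lithium arylpropynide 13 (not isolated), via lithium propargylic alkoxide 14 (not isolated)
Conditions: 12 (1.2 equiv), n-BuLi (1.0 equiv per 12), THF, −78 °C; then 10, −78 °C; then PivCl, −78 °C → rt
Reagents that add atoms: pivaloyl chloride, CC(C)(C)C(=O)Cl
Why: Kinetic deprotonation of the terminal alkyne C–H, 1,2-addition of the acetylide to the enal and in situ O-acylation of the lithium alkoxide give the propargylic ester, the new carbinol centre being formed without control because it later becomes an aromatic CH.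

Step 8
Reactants: 15 (5E)-1,7-bis[4-(benzyloxy)phenyl]-5-[2-(3-methoxyphenyl)ethyl]hept-5-en-2-yn-4-yl 2,2-dimethylpropanoate; 16 carbon monoxide
Product: 17 2,4-bis[4-(benzyloxy)benzyl]-3-hydroxy-5-[2-(3-methoxyphenyl)ethyl]phenyl 2,2-dimethylpropanoate
Conditions: [Rh(CO)2Cl]2 (5 mol %), CO (50 bar), CH2Cl2, 80 °C
Reagents that add atoms: none
Why: Proposed new method: Rh(I) π-activation of the alkyne should trigger a 1,2-shift of the pivalate from the carbinol carbon (future C2) to the neighbouring alkyne carbon (future C3), giving a rhodium carbene at the benzyl-bearing alkyne terminus (future C4) that is held by the pendant alkene as a rhodacyclohexadiene or captures CO as a dienylketene; the closest known reaction type is the Rh-catalysed [5+1] carbonylation of 3-acyloxy-1,4-enynes with terminal alkynes, which has not been shown for an alkyl-substituted internal alkyne. Ring A closes as a six-membered carbocycle in the [5+1] mode, CO becoming C5 and the C4–C5 and C5–C6 bonds arising from CO insertion followed by reductive elimination (or 6π-electrocyclisation of the ketene), after which the cyclohexadienone enolises irreversibly to the phenol. No stereocentre is created, and the racemic carbinol centre ends as C2–H. The selectivity needed is 1,2- over 1,3-acyloxy migration, because the allenyl ester from the 1,3-shift can be carbonylated to a cyclopentenone in a [4+1] process; both shifts are expected to be reversible, and the high CO pressure is chosen to saturate rhodium against η4-binding of a vinylallene while speeding carbene capture, so that material should drain through the aromatising channel. In the substrate, the 1,4-enyne unit traps the carbene intramolecularly, the E alkene puts H and not CH2Ar on the inside of the closing terminus, and the robust pivalate marks O3 apart from O5.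

Step 9
Reactants: 17 2,4-bis[4-(benzyloxy)benzyl]-3-hydroxy-5-[2-(3-methoxyphenyl)ethyl]phenyl 2,2-dimethylpropanoate
Product: 18 3-(benzyloxy)-2,4-bis[4-(benzyloxy)benzyl]-5-[2-(3-methoxyphenyl)ethyl]phenyl 2,2-dimethylpropanoate
Conditions: BnBr, K2CO3, Bu4NI (cat.), DMF, rt → 40 °C
Reagents that add atoms: benzyl bromide, BrCc1ccccc1
Why: Williamson O-benzylation of the C5 phenoxide runs under mild carbonate conditions that should leave the hindered aryl pivalate intact, fixing O5 as an ether that comes off in the last step.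

Step 10
Reactants: 18 3-(benzyloxy)-2,4-bis[4-(benzyloxy)benzyl]-5-[2-(3-methoxyphenyl)ethyl]phenyl 2,2-dimethylpropanoate
Product: 20 1-(benzyloxy)-2,6-bis[4-(benzyloxy)benzyl]-3-methoxy-5-[2-(3-methoxyphenyl)ethyl]benzene, via depivaloylated phenol 19 (not isolated)
Conditions: NaOMe, MeOH/THF, rt → 40 °C; AcOH, concentrate; then MeI, K2CO3, DMF, rt
Reagents that add atoms: iodomethane, CI
Why: Methoxide transesterification releases the aryl pivalate as the only free phenol (O3), and Williamson O-methylation of that phenoxide then installs the C3 methyl ether.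

Step 11
Reactants: 20 1-(benzyloxy)-2,6-bis[4-(benzyloxy)benzyl]-3-methoxy-5-[2-(3-methoxyphenyl)ethyl]benzene
Product: 21 2,6-bis(4-hydroxybenzyl)-3-methoxy-5-[2-(3-methoxyphenyl)ethyl]phenol (target)
Conditions: H2 (1 atm), 10% Pd/C, EtOAc/MeOH, rt
Reagents that add atoms: none
Why: Palladium-catalysed hydrogenolysis should cleave the three aryl benzyl ethers together, the diarylmethane and bibenzyl C–C bonds and the methyl ethers being inert under these conditions.

Compound list
1 | triethyl phosphonoacetate | CCOC(=O)CP(=O)(OCC)OCC | starting material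
2 | 1-(2-bromoethyl)-3-methoxybenzene | COc1cccc(CCBr)c1 | starting material
3 | sodium triethyl phosphonoacetate (sodium salt of 1, not isolated) | CCOC(=O)[CH-]P(=O)(OCC)OCC.[Na+] | intermediate
4 | ethyl 2-(diethoxyphosphoryl)-4-(3-methoxyphenyl)butanoate (racemic) | CCOC(=O)C(CCc1cccc(OC)c1)P(=O)(OCC)OCC | intermediate
5 | 2-[4-(benzyloxy)phenyl]ethanol | OCCc1ccc(OCc2ccccc2)cc1 | starting material
6 | [4-(benzyloxy)phenyl]acetaldehyde | O=CCc1ccc(OCc2ccccc2)cc1 | intermediate
7 | sodium salt of 4 (sodiated phosphonate, not isolated) | CCOC(=O)[C-](CCc1cccc(OC)c1)P(=O)(OCC)OCC.[Na+] | intermediate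
8 | ethyl (2E)-4-[4-(benzyloxy)phenyl]-2-[2-(3-methoxyphenyl)ethyl]but-2-enoate | CCOC(=O)/C(CCc1cccc(OC)c1)=C/Cc1ccc(OCc2ccccc2)cc1 | intermediate
9 | (2E)-4-[4-(benzyloxy)phenyl]-2-[2-(3-methoxyphenyl)ethyl]but-2-en-1-ol | OC/C(CCc1cccc(OC)c1)=C/Cc1ccc(OCc2ccccc2)cc1 | intermediate
10 | (2E)-4-[4-(benzyloxy)phenyl]-2-[2-(3-methoxyphenyl)ethyl]but-2-enal | O=C/C(CCc1cccc(OC)c1)=C/Cc1ccc(OCc2ccccc2)cc1 | intermediate
11 | 4-(benzyloxy)benzyl bromide | BrCc1ccc(OCc2ccccc2)cc1 | starting material
12 | 1-(benzyloxy)-4-(prop-2-yn-1-yl)benzene | C#CCc1ccc(OCc2ccccc2)cc1 | intermediate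
13 | lithium 3-[4-(benzyloxy)phenyl]prop-1-yn-1-ide (not isolated) | [Li+].[C-]#CCc1ccc(OCc2ccccc2)cc1 | intermediate
14 | lithium (5E)-1,7-bis[4-(benzyloxy)phenyl]-5-[2-(3-methoxyphenyl)ethyl]hept-5-en-2-yn-4-olate (racemic, not isolated) | [Li+].[O-]C(C#CCc1ccc(OCc2ccccc2)cc1)/C(CCc1cccc(OC)c1)=C/Cc1ccc(OCc2ccccc2)cc1 | intermediate
15 | (5E)-1,7-bis[4-(benzyloxy)phenyl]-5-[2-(3-methoxyphenyl)ethyl]hept-5-en-2-yn-4-yl 2,2-dimethylpropanoate (racemic) | CC(C)(C)C(=O)OC(C#CCc1ccc(OCc2ccccc2)cc1)/C(CCc1cccc(OC)c1)=C/Cc1ccc(OCc2ccccc2)cc1 | intermediate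
16 | carbon monoxide | [C-]#[O+] | starting material
17 | 2,4-bis[4-(benzyloxy)benzyl]-3-hydroxy-5-[2-(3-methoxyphenyl)ethyl]phenyl 2,2-dimethylpropanoate | COc1cccc(CCc2cc(OC(=O)C(C)(C)C)c(Cc3ccc(OCc4ccccc4)cc3)c(O)c2Cc2ccc(OCc3ccccc3)cc2)c1 | intermediate
18 | 3-(benzyloxy)-2,4-bis[4-(benzyloxy)benzyl]-5-[2-(3-methoxyphenyl)ethyl]phenyl 2,2-dimethylpropanoate | COc1cccc(CCc2cc(OC(=O)C(C)(C)C)c(Cc3ccc(OCc4ccccc4)cc3)c(OCc3ccccc3)c2Cc2ccc(OCc3ccccc3)cc2)c1 | intermediate
19 | 3-(benzyloxy)-2,4-bis[4-(benzyloxy)benzyl]-5-[2-(3-methoxyphenyl)ethyl]phenol (not isolated) | COc1cccc(CCc2cc(O)c(Cc3ccc(OCc4ccccc4)cc3)c(OCc3ccccc3)c2Cc2ccc(OCc3ccccc3)cc2)c1 | intermediate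
20 | 1-(benzyloxy)-2,6-bis[4-(benzyloxy)benzyl]-3-methoxy-5-[2-(3-methoxyphenyl)ethyl]benzene | COc1cccc(CCc2cc(OC)c(Cc3ccc(OCc4ccccc4)cc3)c(OCc3ccccc3)c2Cc2ccc(OCc3ccccc3)cc2)c1 | intermediate
21 | 2,6-bis(4-hydroxybenzyl)-3-methoxy-5-[2-(3-methoxyphenyl)ethyl]phenol (achiral) | COc1cccc(CCc2cc(OC)c(Cc3ccc(O)cc3)c(O)c2Cc2ccc(O)cc2)c1 | target

Total step count: 11 steps.
Longest linear sequence: 9 steps (steps 1, 3, 4, 5, 7, 8, 9, 10, 11 from triethyl phosphonoacetate; the branch from alcohol 5 through step 2 is equally long).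

Steps most likely to fail

Step 8 (the step that bears the label). What may go wrong: the pivalate may migrate in the 1,3-sense to an allenyl ester, which is then carbonylated in a [4+1] manner to a five-membered ketone, so that ring A does not form. The fallback uses known chemistry only; it sets out from enal 10 and comes back at phenol 19.
- Ethynylmagnesium bromide adds to 10 (THF, −78 → 0 °C) to give (4E)-6-[4-(benzyloxy)phenyl]-4-[2-(3-methoxyphenyl)ethyl]hex-4-en-1-yn-3-ol F1.
- Acylation (PivCl, pyridine, DMAP, CH2Cl2) gives (4E)-6-[4-(benzyloxy)phenyl]-4-[2-(3-methoxyphenyl)ethyl]hex-4-en-1-yn-3-yl 2,2-dimethylpropanoate F2, a terminal-alkyne ester of the class for which the Rh-catalysed [5+1] carbonylation is established.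
- Under [Rh(CO)2Cl]2, CO, CH2Cl2, 80 °C it should give 4-[4-(benzyloxy)benzyl]-3-hydroxy-5-[2-(3-methoxyphenyl)ethyl]phenyl 2,2-dimethylpropanoate F3, in which C4 carries hydrogen.
- Magnesium-mediated ortho-formylation (MgCl2, Et3N, paraformaldehyde, MeCN, reflux) can only take place at C4, the one free position ortho to the C5 hydroxyl, and gives 4-[4-(benzyloxy)benzyl]-2-formyl-3-hydroxy-5-[2-(3-methoxyphenyl)ethyl]phenyl 2,2-dimethylpropanoate F4.
- Benzylation of the C5 hydroxyl (BnBr, K2CO3, DMF) gives 3-(benzyloxy)-4-[4-(benzyloxy)benzyl]-2-formyl-5-[2-(3-methoxyphenyl)ethyl]phenyl 2,2-dimethylpropanoate F5.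
- Addition of commercial 4-(benzyloxy)phenylmagnesium bromide (THF, −78 → 0 °C), followed by NaOMe/MeOH in the same flask to remove the pivalate wherever it then sits, gives 3-(benzyloxy)-4-[4-(benzyloxy)benzyl]-2-{[4-(benzyloxy)phenyl](hydroxy)methyl}-5-[2-(3-methoxyphenyl)ethyl]phenol F6.
- Ionic deoxygenation of the doubly benzylic carbinol (Et3SiH, BF3·OEt2, CH2Cl2, −40 °C) gives phenol 19, which is methylated as in the second stage of step 10.

Step 3. What may go wrong: incomplete E selectivity, base-induced migration of the new double bond into conjugation with the arene, and aldol self-condensation of the enolisable arylacetaldehyde. The fallback sets out from benzyl bromide 11 (with bromide 2 as second component) and comes back at allylic alcohol 9, so that steps 1–4 are bypassed.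
- Copper-catalysed coupling of 11 with propargyl alcohol (CuI, NaI, Cs2CO3, MeCN, rt) gives 4-[4-(benzyloxy)phenyl]but-2-yn-1-ol F7.
- Bromide 2 is converted with magnesium in THF into [2-(3-methoxyphenyl)ethyl]magnesium bromide F8.
- The hydroxyl of F7 is deprotonated with EtMgBr, and copper-catalysed anti-carbomagnesiation with F8 follows (CuI 10 mol %, THF/Et2O, −10 °C → rt; aqueous NH4Cl).
- The alkoxide directs the alkyl group to the alkyne carbon next to the carbinol and the metal, later hydrogen, to the distal carbon from the opposite side. The CH2CH2Ar' group thus ends cis to CH2Ar and the CH2OH group trans to it, which is the E geometry of 9.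

Step 6. What may go wrong: propargyl-to-allenyl isomerisation of the product by the basic Grignard reagent, Wurtz-type homocoupling of the benzylic bromide, and double benzylation of the acetylide. The fallback sets out from aldehyde 6, already made in step 2, and comes back at alkyne 12. Seyferth–Gilbert homologation with the Ohira–Bestmann reagent (dimethyl (1-diazo-2-oxopropyl)phosphonate, K2CO3, MeOH, 0 °C → rt) turns the aldehyde carbon into the terminal alkyne by a one-carbon homologation. This avoids the organometallic coupling and makes no new compound.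

Further compounds
F1 | step 8 | (4E)-6-[4-(benzyloxy)phenyl]-4-[2-(3-methoxyphenyl)ethyl]hex-4-en-1-yn-3-ol (racemic) | OC(C#C)/C(CCc1cccc(OC)c1)=C/Cc1ccc(OCc2ccccc2)cc1
F2 | step 8 | (4E)-6-[4-(benzyloxy)phenyl]-4-[2-(3-methoxyphenyl)ethyl]hex-4-en-1-yn-3-yl 2,2-dimethylpropanoate (racemic) | CC(C)(C)C(=O)OC(C#C)/C(CCc1cccc(OC)c1)=C/Cc1ccc(OCc2ccccc2)cc1
F3 | step 8 | 4-[4-(benzyloxy)benzyl]-3-hydroxy-5-[2-(3-methoxyphenyl)ethyl]phenyl 2,2-dimethylpropanoate | COc1cccc(CCc2cc(OC(=O)C(C)(C)C)cc(O)c2Cc2ccc(OCc3ccccc3)cc2)c1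
F4 | step 8 | 4-[4-(benzyloxy)benzyl]-2-formyl-3-hydroxy-5-[2-(3-methoxyphenyl)ethyl]phenyl 2,2-dimethylpropanoate | COc1cccc(CCc2cc(OC(=O)C(C)(C)C)c(C=O)c(O)c2Cc2ccc(OCc3ccccc3)cc2)c1
F5 | step 8 | 3-(benzyloxy)-4-[4-(benzyloxy)benzyl]-2-formyl-5-[2-(3-methoxyphenyl)ethyl]phenyl 2,2-dimethylpropanoate | COc1cccc(CCc2cc(OC(=O)C(C)(C)C)c(C=O)c(OCc3ccccc3)c2Cc2ccc(OCc3ccccc3)cc2)c1
F6 | step 8 | 3-(benzyloxy)-4-[4-(benzyloxy)benzyl]-2-{[4-(benzyloxy)phenyl](hydroxy)methyl}-5-[2-(3-methoxyphenyl)ethyl]phenol (racemic) | COc1cccc(CCc2cc(O)c(C(O)c3ccc(OCc4ccccc4)cc3)c(OCc3ccccc3)c2Cc2ccc(OCc3ccccc3)cc2)c1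
F7 | step 3 | 4-[4-(benzyloxy)phenyl]but-2-yn-1-ol | OCC#CCc1ccc(OCc2ccccc2)cc1
F8 | step 3 | [2-(3-methoxyphenyl)ethyl]magnesium bromide | COc1cccc(CC[Mg]Br)c1
F0 | step 6 | none | none
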